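## Retrosynthetic overview

1. The target is the cis-2-aryl-3-(hydroxymethyl)-1,4-benzodioxane dimer of two 5-hydroxyconiferyl units. Both benzene rings are bought; the 1,4-dioxane is the only ring that has to be made.
2. Last disconnection: one hydride reduction of the resolved cis diester turns two CO2Et groups into CH2OH and removes two aryl pivalates.
3. cis from trans: C8 is reset by kinetic protonation of the C9 ester enolate, so the ring-forming step only has to deliver the ring and C7.
4. Ring formation: the dioxane (O4–C8 first, then O5–C7) arises in one operation by oxidative 8–O–4 radical coupling of two molecules of ethyl 5-hydroxyferulate, followed by intramolecular trapping of the p-quinone methide by the neighbouring 5-OH.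
5. The monomer comes from 5-hydroxyvanillin by Wittig olefination.

## Assumptions and conventions

- Assumption: 3,4-dihydroxy-5-methoxybenzaldehyde (5-hydroxyvanillin) is taken as a catalogue compound.
- Ring A is the benzo ring of the benzodioxane and ring B is the pendant aryl group. C7 is the dioxane carbon that carries ring B and C8 is the dioxane carbon that carries C9. O4 and O5 are the ring A oxygens on C8 and C7.
- The target is (7S,8R), with ring B and CH2OH cis. In the C9 esters the same cis geometry is (7S,8S), because CO2Et outranks C7 in the priority order.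
- Racemates are drawn and named as the enantiomer that is carried on; the mirror image is present in equal amount.

## Route

Step 1
Reactants: 1 3,4-dihydroxy-5-methoxybenzaldehyde; 2 ethyl 2-(triphenylphosphoranylidene)acetate (1.3 equiv)
Product: 3 ethyl (E)-3-(3,4-dihydroxy-5-methoxyphenyl)prop-2-enoate
Conditions: toluene, 90 °C, 6 h
Reagents that add atoms: none
Why: Wittig olefination with a stabilised ylide, which tolerates the free phenols and gives the (E)-cinnamate; no stereocentre is formed.

Step 2
Reactants: 3 ethyl (E)-3-(3,4-dihydroxy-5-methoxyphenyl)prop-2-enoate (two molecules)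
Product: 5 racemic trans diester ethyl (2R,3S)-rel-3-(3,4-dihydroxy-5-methoxyphenyl)-6-[(E)-3-ethoxy-3-oxoprop-1-enyl]-8-methoxy-2,3-dihydro-1,4-benzodioxine-2-carboxylate, via p-quinone methide 4 (not isolated)
Conditions: Ag2O (0.55 equiv), toluene/acetone 2:1, 23 °C, dark, N2, 16 h; filtration through Celite
Reagents that add atoms: none
Why: Biomimetic oxidative phenol coupling in which Ag2O takes one electron and one proton from the 4-OH of two molecules of 3, the 4-O centre of one radical joins C8 of the other (8–O–4 radical coupling, C8 formed without facial control and therefore racemic), and the neighbouring 5-OH of ring A then adds to C7 of the p-quinone methide 4 (intramolecular oxa-1,6-addition) with H8 eclipsing the quinone methide plane to avoid A(1,3) strain, which gives the trans ring; the small amount of cis isomer formed beside it is carried along, because step 4 resets C8 in both.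

Step 3
Reactants: 5 racemic trans diester
Product: 6 racemic trans bis-pivalate ethyl (2R,3S)-rel-3-[3-methoxy-4,5-bis(2,2-dimethylpropanoyloxy)phenyl]-6-[(E)-3-ethoxy-3-oxoprop-1-enyl]-8-methoxy-2,3-dihydro-1,4-benzodioxine-2-carboxylate
Conditions: PivCl (2.6 equiv), Et3N (3 equiv), DMAP (0.1 equiv), CH2Cl2, 0 → 23 °C
Reagents that add atoms: pivaloyl chloride, CC(C)(C)C(=O)Cl
Why: DMAP-catalysed O-acylation of both phenols of ring B; the pivalates have no α-hydrogen, keep ring B from forming a phenoxide (so the C7–O bond cannot open through a quinone methide in the base step that follows) and are removed by the final hydride reduction; no stereocentre is touched.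

Step 4
Reactants: 6 racemic trans bis-pivalate
Product: 8 racemic cis bis-pivalate ethyl (2S,3S)-rel-3-[3-methoxy-4,5-bis(2,2-dimethylpropanoyloxy)phenyl]-6-[(E)-3-ethoxy-3-oxoprop-1-enyl]-8-methoxy-2,3-dihydro-1,4-benzodioxine-2-carboxylate, via lithium ester enolate 7 (not isolated)
Conditions: LiN(iPr)2 (1.15 equiv), THF, −78 °C, 10 min; 2,6-di-tert-butylphenol (3 equiv), THF, −78 °C; AcOH, −78 → 0 °C
Reagents that add atoms: none
Why: Zimmerman-type kinetic protonation of an ester enolate, in which irreversible deprotonation at C8 (the only acidic C–H) gives the exocyclic enolate 7, the C7 aryl group turns pseudo-axial to avoid A(1,3) strain with the enolate oxygen substituents and shields one face, and the bulky phenol delivers the proton to C8 anti to the aryl group (also the axial trajectory) so that CO2Et ends up cis to ring B; C7 is not touched, trans and cis 6 converge on the same enolate, and the short time at −78 °C keeps β-elimination of the ring A aryloxide in check.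

Step 5
Reactants: 8 racemic cis bis-pivalate
Product: 9 ethyl (2S,3S)-3-[3-methoxy-4,5-bis(2,2-dimethylpropanoyloxy)phenyl]-6-[(E)-3-ethoxy-3-oxoprop-1-enyl]-8-methoxy-2,3-dihydro-1,4-benzodioxine-2-carboxylate, the (7S,8S) enantiomer
Conditions: preparative HPLC on amylose tris(3,5-dimethylphenylcarbamate) immobilised on silica, n-hexane/i-PrOH 85:15, 25 °C
Reagents that add atoms: none
Why: Resolution by chromatography on a chiral stationary phase, in which no bond is made or broken and the neutral eluent leaves the base-sensitive C8 centre alone; the (7S,8S) fraction is identified by electronic circular dichroism or X-ray analysis, and the other enantiomer can be returned to racemic 6 with DBU through retro-oxa-Michael opening and re-closure.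

Step 6
Reactants: 9 the (7S,8S) cis bis-pivalate diester
Product: 10 5-[(2S,3R)-3-(hydroxymethyl)-7-[(E)-3-hydroxyprop-1-enyl]-5-methoxy-2,3-dihydro-1,4-benzodioxin-2-yl]-3-methoxybenzene-1,2-diol, the (7S,8R) target
Conditions: iBu2AlH (12 equiv), CH2Cl2, −78 → −40 °C; aqueous KNaC4H4O6, EtOAc, 0 °C, argon
Reagents that add atoms: none
Why: Hydride reduction of esters with iBu2AlH, in which both ethyl esters give primary alcohols by 1,2-addition (the cinnamate gives the (E)-allylic alcohol without conjugate reduction) and both aryl pivalates are cleaved reductively in the same flask; no base is present, so C8 keeps its configuration and is fixed once C9 is CH2OH (the descriptor changes from 8S to 8R only because CH2OH ranks below C7), and the cold neutral tartrate work-up avoids ionisation of the C7–O bond of the free p-hydroxyaryl product.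

## Compound list

1 | 3,4-dihydroxy-5-methoxybenzaldehyde (5-hydroxyvanillin) | COc1cc(C=O)cc(O)c1O | starting material
2 | ethyl 2-(triphenylphosphoranylidene)acetate | CCOC(=O)C=P(c1ccccc1)(c1ccccc1)c1ccccc1 | starting material
3 | ethyl (E)-3-(3,4-dihydroxy-5-methoxyphenyl)prop-2-enoate (ethyl 5-hydroxyferulate) | CCOC(=O)/C=C/c1cc(O)c(O)c(OC)c1 | intermediate
4 | 8–O–4-coupled p-quinone methide, racemic at C8, (8R) shown, not isolated | CCOC(=O)/C=C/c1cc(O)c(O[C@@H](C(=O)OCC)C=C2C=C(OC)C(=O)C(O)=C2)c(OC)c1 | intermediate
5 | racemic trans diester, (7S,8R) shown: ethyl (2R,3S)-rel-3-(3,4-dihydroxy-5-methoxyphenyl)-6-[(E)-3-ethoxy-3-oxoprop-1-enyl]-8-methoxy-2,3-dihydro-1,4-benzodioxine-2-carboxylate | COc1cc([C@@H]2Oc3cc(/C=C/C(=O)OCC)cc(OC)c3O[C@H]2C(=O)OCC)cc(O)c1O | intermediate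
6 | racemic trans bis-pivalate, (7S,8R) shown: ethyl (2R,3S)-rel-3-[3-methoxy-4,5-bis(2,2-dimethylpropanoyloxy)phenyl]-6-[(E)-3-ethoxy-3-oxoprop-1-enyl]-8-methoxy-2,3-dihydro-1,4-benzodioxine-2-carboxylate | COc1cc([C@@H]2Oc3cc(/C=C/C(=O)OCC)cc(OC)c3O[C@H]2C(=O)OCC)cc(OC(=O)C(C)(C)C)c1OC(=O)C(C)(C)C | intermediate
7 | lithium C8 ester enolate of 6, racemic, (7S) shown, not isolated | [Li+].CCOC([O-])=C1Oc2c(OC)cc(/C=C/C(=O)OCC)cc2O[C@H]1c3cc(OC)c(OC(=O)C(C)(C)C)c(OC(=O)C(C)(C)C)c3 | intermediate
8 | racemic cis bis-pivalate, (7S,8S) shown: ethyl (2S,3S)-rel-3-[3-methoxy-4,5-bis(2,2-dimethylpropanoyloxy)phenyl]-6-[(E)-3-ethoxy-3-oxoprop-1-enyl]-8-methoxy-2,3-dihydro-1,4-benzodioxine-2-carboxylate | COc1cc([C@@H]2Oc3cc(/C=C/C(=O)OCC)cc(OC)c3O[C@@H]2C(=O)OCC)cc(OC(=O)C(C)(C)C)c1OC(=O)C(C)(C)C | intermediate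
9 | single (7S,8S) enantiomer: ethyl (2S,3S)-3-[3-methoxy-4,5-bis(2,2-dimethylpropanoyloxy)phenyl]-6-[(E)-3-ethoxy-3-oxoprop-1-enyl]-8-methoxy-2,3-dihydro-1,4-benzodioxine-2-carboxylate | COc1cc([C@@H]2Oc3cc(/C=C/C(=O)OCC)cc(OC)c3O[C@@H]2C(=O)OCC)cc(OC(=O)C(C)(C)C)c1OC(=O)C(C)(C)C | intermediate
10 | 5-[(2S,3R)-3-(hydroxymethyl)-7-[(E)-3-hydroxyprop-1-enyl]-5-methoxy-2,3-dihydro-1,4-benzodioxin-2-yl]-3-methoxybenzene-1,2-diol, (7S,8R), cis | COc1cc([C@@H]2Oc3cc(/C=C/CO)cc(OC)c3O[C@@H]2CO)cc(O)c1O | target

## Step count and risks

Total step count: 6. Longest linear sequence: 6 steps (1 → 3 → 5 → 6 → 8 → 9 → 10).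

The three steps most likely to fail are 2, 4 and 6.

**Step 2.** The free catechol of ring B in 5 is itself oxidisable, so chain growth and quinone formation can consume the dimer. The fallback sets out from 3 and comes back at 6, and replaces the homodimerisation by a cross-coupling with a blocked partner. Compound 3 is acylated with PivCl (1.0 equiv) and pyridine at −20 °C at the less hindered, less acidic 5-OH to give ethyl (E)-3-[4-hydroxy-3-methoxy-5-(2,2-dimethylpropanoyloxy)phenyl]prop-2-enoate F1, which can only act as the C8 radical and quinone methide partner. Slow addition of 3 to F1 (2 equiv) and Ag2CO3 in toluene/acetone gives the racemic trans mono-pivalate F2, which has no catechol left and cannot grow further. Pivaloylation of its remaining 4-OH (PivCl, Et3N, DMAP) gives 6.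

**Step 4.** The free enolate 7 can expel the ring A aryloxide (ring opening), or the facial ratio of the protonation can be poor. The fallback sets out from 6 and comes back at 8, and never leaves the enolate free. LiN(iPr)2 is added to 6 in the presence of Me3SiCl at −78 °C (internal quench) to give the ketene silyl acetal F3, a covalent species that cannot eliminate. Neutral F3 is then protonated at C8 with a hindered Brønsted acid (2,6-di-tert-butylpyridinium triflate, CH2Cl2, −78 °C), again anti to the pseudo-axial aryl group, and aqueous work-up gives 8.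

**Step 6.** Once the pivalates are cleaved, ring B is an aluminium phenoxide in a Lewis-acidic medium, which may let C7 epimerise to the trans series, and the hindered 4-pivalate may resist. The fallback sets out from 5 and comes back at 10, and changes the end game to silyl protection with a buffered fluoride release as the last operation.
- TBSCl and imidazole in DMF convert 5 into the racemic trans bis(silyl ether) F4.
- The same enolisation and kinetic protonation as in step 4 give the racemic cis bis(silyl ether) F5.
- Chromatography on the chiral phase of step 5 gives the (7S,8S) enantiomer F6.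
- iBu2AlH at −78 °C reduces only the two ethyl esters and gives the bis(silyl ether) diol F7.
- Bu4NF buffered with AcOH (THF, 0 °C) frees the catechol and gives 10.

## Further compounds

F1 | step 2 | ethyl (E)-3-[4-hydroxy-3-methoxy-5-(2,2-dimethylpropanoyloxy)phenyl]prop-2-enoate | CCOC(=O)/C=C/c1cc(OC)c(O)c(OC(=O)C(C)(C)C)c1
F2 | step 2 | racemic trans mono-pivalate, (7S,8R) shown: ethyl (2R,3S)-rel-3-[4-hydroxy-3-methoxy-5-(2,2-dimethylpropanoyloxy)phenyl]-6-[(E)-3-ethoxy-3-oxoprop-1-enyl]-8-methoxy-2,3-dihydro-1,4-benzodioxine-2-carboxylate | COc1cc([C@@H]2Oc3cc(/C=C/C(=O)OCC)cc(OC)c3O[C@H]2C(=O)OCC)cc(OC(=O)C(C)(C)C)c1O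
F3 | step 4 | ketene silyl acetal of 6 (C8=C9, O-SiMe3), racemic, (7S) shown | CCOC(O[Si](C)(C)C)=C1Oc2c(OC)cc(/C=C/C(=O)OCC)cc2O[C@H]1c3cc(OC)c(OC(=O)C(C)(C)C)c(OC(=O)C(C)(C)C)c3
F4 | step 6 | racemic trans bis(tert-butyldimethylsilyl ether) of 5, (7S,8R) shown | COc1cc([C@@H]2Oc3cc(/C=C/C(=O)OCC)cc(OC)c3O[C@H]2C(=O)OCC)cc(O[Si](C)(C)C(C)(C)C)c1O[Si](C)(C)C(C)(C)C
F5 | step 6 | racemic cis bis(tert-butyldimethylsilyl ether) diester, (7S,8S) shown | COc1cc([C@@H]2Oc3cc(/C=C/C(=O)OCC)cc(OC)c3O[C@@H]2C(=O)OCC)cc(O[Si](C)(C)C(C)(C)C)c1O[Si](C)(C)C(C)(C)C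
F6 | step 6 | (7S,8S) cis bis(tert-butyldimethylsilyl ether) diester, single enantiomer | COc1cc([C@@H]2Oc3cc(/C=C/C(=O)OCC)cc(OC)c3O[C@@H]2C(=O)OCC)cc(O[Si](C)(C)C(C)(C)C)c1O[Si](C)(C)C(C)(C)C
F7 | step 6 | (7S,8R) cis bis(tert-butyldimethylsilyl ether) of the target diol | COc1cc([C@@H]2Oc3cc(/C=C/CO)cc(OC)c3O[C@@H]2CO)cc(O[Si](C)(C)C(C)(C)C)c1O[Si](C)(C)C(C)(C)C
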